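(The earlier runs and the new flask were generated by integration from invented constants; the scatter is artificial.)

- zeta: substrate 0.80 M; reagent 0.48 M; free catalyst 7.6 mM; the very flask that is asked about, followed so far
- flask: substrate 0.80 M; reagent 0.480 M; free catalyst 7.6 mM; time 8.0 d

zeta run (percent of the substrate charged)

| time / d | target / % |
|---|---|
| 0.333 | 13.5 |
| 1.04 | 30.6 |
| 1.67 | 36.1 |
| 3.00 | 40.4 |
| 4.00 | 41.4 |
| 5.00 | 40.8 |
| 6.00 | 41.9 |

(readings scatter by 0.5 percentage points)

- summer: at 8.0 d add reagent, 100 % of the amount charged, then wait 15 d
- winter: change nothing and wait 15 d more
- midnight: at 8.0 d take out 90 % of the target then present, then wait 15 d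
- noon: at 8.0 d add free catalyst, 50.0 % of the amount charged, then wait 15 d

- removed target is counted in
- additions bring no volume worth counting

1. target, in percent of the substrate first charged, at 8.0 d
2. the option that brings most further target ("none" if no option brings more than 2 percentage points) (summer / winter / midnight / noon / none)
3. target present, with what was taken out counted in, in percent of the substrate first charged, after summer
4. target present, with what was taken out counted in, in percent of the substrate first charged, after midnight

If the flat stretch of the zeta run looks to you like equilibrium, hold the next charge back, since a catalyst that dies ends a curve on the same kind of flat line. Under equilibrium you would add reagent, and under a dead catalyst you would add free catalyst, which takes 3.80 mM against 0.480 M of reagent, far less; my own reckoning tries the dead catalyst as its working picture, which is a choice and not a finding, and puts a number on it.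

The last readings of the target in zeta, which is the flask asked about, average 41.4 % of the substrate charged, and at one reagent per target that reading leaves 31.1 % of the reagent, or 0.149 M. The plain turnover number, 43.5 targets per catalyst charged, promises 0.165 M from the noon addition, more than that reagent, so this first answer cannot stand.

Put it back in and go round. If each round of a working catalyst ends either in taking up reagent or in death, turnovers per catalyst follow the free reagent, and the reagent falls exponentially with catalyst lost. So I carry the reach of the catalyst, the natural logarithm of reagent charged over reagent left at the stop, per amount of catalyst charged, which is 0.154 mM⁻¹. At noon the reach leaves 17.3 % of the reagent, a gain of 8.2 percentage points, and I expect summer and midnight to stay at the plateau, so I would charge noon.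

The forecast agrees on the present, 41.5 % within 40.9 % to 42.1 %, and then differs from me by naming summer: “Extra reagent helps under both surviving pictures, so summer is best.” It gives 67 % after summer and 52 % after midnight.

The flask gives 41.3 %, and noon is best with 8.1 points more, against 0.018 points from summer; summer ends at 41.4 % and midnight at 41.4 %, with spent catalyst at >99.9 % of the catalyst charged at 8.00 d.

    catalyst intermediate B ⇌ free catalyst + target (K = 2.50 M, k = 0.680 min⁻¹)
    substrate + free catalyst ⇌ catalyst intermediate A (K = 33.0 L mol⁻¹, k = 0.0770 L mol⁻¹ min⁻¹)
    reagent + catalyst intermediate A ⇌ catalyst intermediate B (K = 52.0 L mol⁻¹, k = 0.330 L mol⁻¹ min⁻¹)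
    catalyst intermediate A → spent catalyst (k = 0.00210 min⁻¹)

Charged with 0.0030 M of free catalyst, the same flask should by the reach keep 63.0 % of its reagent and make 22.2 % target; that neighbour held 63 % of its reagent and 22.3 % target.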